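The target (uliginosin B) is disconnected at the O1–C2 and C4–C4a bonds of its 2,2-dimethyl-2H-pyran. The key step is a formal [3+3] annulation of prenal onto the fully assembled methylene-bridged dimer. Amine-catalysed condensation at the single unsubstituted carbon of the phloroglucinol ring (future C4a, flanked by the future C5–OH and C8a–O) gives a vinyl ortho-quinone methide that closes by oxa-6π electrocyclisation, the species an oxidised prenyl group would give in biosynthesis. The isobutyryl chelate differentiates the two flanking oxygens, so the oxygen para to the ketone becomes the ring oxygen. The precursor is the chromene-free dimer, assembled from isobutyrylfilicinic acid and isobutyrylphloroglucinol through a one-carbon Mannich linchpin.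

Key step: step 4

Remark: the target has no stereocentre and no stereogenic double bond, so it is achiral and no enantioselective step is needed; all compounds are drawn in the enol tautomer of the target SMILES.

Step 1
Reactants: 1 phloroglucinol; 2 isobutyryl chloride
Product: 3 phlorisobutyrophenone
Conditions: AlCl3 (3.5 equiv), PhNO2/CH2Cl2, 0 °C → 45 °C; then ice/1 M HCl
Reagents that add atoms: none
Why: Friedel–Crafts acylation of the strongly activated triol should stop at the mono-ketone because the aluminium-chelated aryl ketone deactivates the ring towards a second acylation.

Step 2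
Reactants: 3 phlorisobutyrophenone
Product: 5 isobutyrylfilicinic acid, via C-methyl intermediate 4 (not isolated)
Conditions: NaOMe (3 equiv), MeI (2.5 equiv), MeOH, 0 °C → rt; then 1 M HCl
Reagents that add atoms: iodomethane, CI
Why: Dearomatising double C-methylation of the phloroglucinol phenoxide (twice at the same carbon, via 4) should work because the C-methylated carbon remains the most nucleophilic site and the gem-dimethyl enolised triketone formed is a vinylogous acid whose delocalised anion resists further alkylation.

Step 3
Reactants: 5 isobutyrylfilicinic acid; 3 phlorisobutyrophenone (3 equiv)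
Product: 8 methylene-bridged dimer, via Mannich base 6 (not isolated), via methylene trione 7 (not isolated)
Conditions: CH2=NMe2+ I− (1.0 equiv), MeCN, 0 °C → rt; then 3 (3 equiv), NaOAc (1.1 equiv), 50 °C
Reagents that add atoms: N,N-dimethylmethyleneiminium iodide (Eschenmoser's salt), C=[N+](C)C.[I-]
Why: Mannich reaction at the only CH of the enolic triketone gives 6, E1cB loss of dimethylamine gives the 2-methylene-1,3-dione 7, and a Friedel–Crafts-type Michael addition of a ring carbon of 3 (in excess, to suppress double alkylation) followed by re-aromatisation should give 8, the one-carbon unit being bound to 5 beforehand so that 3 cannot dimerise with itself.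

Step 4
Reactants: 8 methylene-bridged dimer; 9 prenal (3-methylbut-2-enal, 1.5 equiv)
Product: 11 uliginosin B (target), via oxatriene 10 (not isolated)
Conditions: ethylenediammonium diacetate (EDDA, 20 mol %), toluene/THF, 80 °C
Reagents that add atoms: none
Why: EDDA converts prenal into its iminium ion, which is attacked by C5 of the aromatic ring of 8 (the only ring CH, flanked by two hydroxyls); loss of the amine and of water gives the vinyl ortho-quinone methide (1-oxatriene) 10, which closes thermally by a disrotatory oxa-6π electrocyclisation in which the dienone oxygen bonds to the CMe2 terminus. The closest known reaction is the amine-catalysed formal [3+3] chromene annulation (Knoevenagel condensation/oxa-6π electrocyclisation) of resorcinols and acylphloroglucinols with α,β-unsaturated aldehydes, and 10 is also the species through which an oxidative cyclisation of a prenyl side chain would pass. The pyran is the only ring closed, by 6π-electrocyclic O–C bond formation after intermolecular C–C bond formation, and no stereocentre is created. Site selectivity is secured by the substrate, because the aromatic ring has one free carbon and the filicinic ring has none (its C2, C4 and C6 are fully substituted), so neither a second annulation nor reaction on the other ring is possible. Closure must occur through the hydroxyl para to the isobutyryl group (next to the methylene bridge): this is the most acidic phenol and is not held in the six-membered ketone chelate that ties up the other flanking hydroxyl, so the dienone carbonyl of 10 is expected to sit there, as in the annulation of 2,4-dihydroxyacetophenone, which gives the 5-hydroxy-6-acyl chromene. The buffered, weakly acidic amine salt and moderate temperature are chosen because the methylene bridge can scramble by retro-Michael cleavage under alkaline conditions.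

Compound list
1 | phloroglucinol (benzene-1,3,5-triol) | Oc1cc(O)cc(O)c1 | starting material
2 | isobutyryl chloride (2-methylpropanoyl chloride) | CC(C)C(Cl)=O | starting material
3 | phlorisobutyrophenone, 2-methyl-1-(2,4,6-trihydroxyphenyl)propan-1-one | CC(C)C(=O)c1c(O)cc(O)cc1O | intermediate
4 | 2-methyl-1-(2,4,6-trihydroxy-3-methylphenyl)propan-1-one (mono-C-methyl intermediate, not isolated) | CC(C)C(=O)c1c(O)cc(O)c(C)c1O | intermediate
5 | isobutyrylfilicinic acid, 3,5-dihydroxy-4,4-dimethyl-2-(2-methylpropanoyl)cyclohexa-2,5-dien-1-one | CC(C)C(=O)C1=C(O)C(C)(C)C(O)=CC1=O | intermediate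
6 | Mannich base, 6-[(dimethylamino)methyl]-3,5-dihydroxy-4,4-dimethyl-2-(2-methylpropanoyl)cyclohexa-2,5-dien-1-one (not isolated) | CC(C)C(=O)C1=C(O)C(C)(C)C(O)=C(CN(C)C)C1=O | intermediate
7 | methylene trione, 5-hydroxy-6,6-dimethyl-2-methylidene-4-(2-methylpropanoyl)cyclohex-4-ene-1,3-dione (not isolated) | CC(C)C(=O)C1=C(O)C(C)(C)C(=O)C(=C)C1=O | intermediate
8 | methylene-bridged dimer, 3,5-dihydroxy-4,4-dimethyl-2-(2-methylpropanoyl)-6-{[2,4,6-trihydroxy-3-(2-methylpropanoyl)phenyl]methyl}cyclohexa-2,5-dien-1-one | CC(C)C(=O)C1=C(O)C(C)(C)C(O)=C(Cc2c(O)c(C(=O)C(C)C)c(O)cc2O)C1=O | intermediate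
9 | prenal (3-methylbut-2-enal) | CC(C)=CC=O | starting material
10 | oxatriene (vinyl ortho-quinone methide), 3,5-dihydroxy-6-{[2,4-dihydroxy-5-(3-methylbut-2-enylidene)-3-(2-methylpropanoyl)-6-oxocyclohexa-1,3-dien-1-yl]methyl}-4,4-dimethyl-2-(2-methylpropanoyl)cyclohexa-2,5-dien-1-one (not isolated) | CC(C)C(=O)C1=C(O)C(C)(C)C(O)=C(CC2=C(O)C(C(=O)C(C)C)=C(O)C(=CC=C(C)C)C2=O)C1=O | intermediate
11 | uliginosin B, 3,5-dihydroxy-6-{[5,7-dihydroxy-2,2-dimethyl-6-(2-methylpropanoyl)-2H-chromen-8-yl]methyl}-4,4-dimethyl-2-(2-methylpropanoyl)cyclohexa-2,5-dien-1-one | CC(C)C(=O)C1=C(O)C(C)(C)C(O)=C(Cc2c(O)c(C(=O)C(C)C)c(O)c3c2OC(C)(C)C=C3)C1=O | target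

Total step count: 4. Longest linear sequence: 4 steps (1 → 3 → 5 → 8 → 11); compound 3 enters twice (steps 2 and 3).

Steps most likely to fail

Step 4 (key step). The electrocyclisation may close through the ketone-chelated oxygen instead of the para oxygen, giving the regioisomeric chromene. The methylene bridge may also cleave by retro-Michael reaction under amine catalysis and heat, scrambling the two halves. The fallback builds the pyran before the bridge, with the ring oxygen fixed by construction. It sets out from compound 3: selective O-alkylation of the non-chelated 4-OH with 3-chloro-3-methylbut-1-yne (K2CO3, KI, CuI cat., acetone, 60 °C) should give aryl propargyl ether F1. Heating F1 in DMF at 130 °C should trigger the aryl propargyl ether Claisen rearrangement, 1,5-hydrogen shift and oxa-6π closure in one operation; the ether oxygen para to the ketone necessarily becomes the ring oxygen, giving chromene F2. F2 has a single free aromatic CH (C8) and is then alkylated by Mannich base 6 (made from 5 as in step 3, reacting via 7; NaOAc, MeCN, 50 °C), which comes back to the route at compound 11. The pyran remains the only ring closed in the synthesis.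

Step 3. Compound 3 may be alkylated twice (trimer formation), and 6 may revert to 5 by retro-Mannich reaction, which would then capture 7 to give the filicinic homodimer. The fallback reverses the roles of the two halves. It sets out from compound 3: Mannich reaction with aqueous formaldehyde and dimethylamine (1 equiv each, EtOH, rt) should give mono-Mannich base F3, which is purified from any bis-adduct. Heating F3 with 5 (1.2 equiv) in dioxane at 90 °C, where 5 protonates the amine and its enolate is the only carbon nucleophile with a single reactive site, should transfer the benzylic carbon to C6 of 5 with loss of dimethylamine, coming back to the route at compound 8.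

Step 2. Methylation may stop early, go on to the second ring carbon or occur on oxygen, giving mixtures that are hard to separate. The fallback blocks the second ring carbon with a removable acyl group. It sets out from compound 3: a second Friedel–Crafts acylation with 2 (AlCl3, PhNO2, 60 °C) should give 2,4-diisobutyrylphloroglucinol F4, which has only one ring CH. MeI/NaOMe in MeOH can then only gem-dimethylate that carbon, giving the symmetric 3,5-diisobutyrylfilicinic acid F5. Partial acidolytic deacylation (80 % H2SO4, 80 °C) should remove one of the two equivalent acyl groups and come back to the route at compound 5.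

Further compounds
F1 | step 4 | 1-{2,6-dihydroxy-4-[(2-methylbut-3-yn-2-yl)oxy]phenyl}-2-methylpropan-1-one | CC(C)C(=O)c1c(O)cc(OC(C)(C)C#C)cc1O
F2 | step 4 | 1-(5,7-dihydroxy-2,2-dimethyl-2H-chromen-6-yl)-2-methylpropan-1-one | CC(C)C(=O)c1c(O)cc2OC(C)(C)C=Cc2c1O
F3 | step 3 | 1-{3-[(dimethylamino)methyl]-2,4,6-trihydroxyphenyl}-2-methylpropan-1-one | CC(C)C(=O)c1c(O)cc(O)c(CN(C)C)c1O
F4 | step 2 | 1,1'-(2,4,6-trihydroxy-1,3-phenylene)bis(2-methylpropan-1-one) | CC(C)C(=O)c1c(O)cc(O)c(C(=O)C(C)C)c1O
F5 | step 2 | 3,5-dihydroxy-4,4-dimethyl-2,6-bis(2-methylpropanoyl)cyclohexa-2,5-dien-1-one | CC(C)C(=O)C1=C(O)C(C)(C)C(O)=C(C(=O)C(C)C)C1=O
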